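(The numbers in the tables come from a simulation with made-up constants.)

- Two questions stood before me: the excess of left-handed product over right-handed product at the end of the violet, red and green flasks, and how that row runs.

the same everywhere: left-handed substrate 0.56 M; right-handed substrate 0.56 M; catalyst 56 mM

|  | solid reagent | remark | time |
|---|---|---|---|
| north-west | 0.96 M | run made earlier |  |
| north-east | 1.6 M | run made earlier |  |
| north | 2.9 M | run made earlier |  |
| violet | 0.800 M |  | 20 d |
| red | 1.50 M |  | 20 d |
| green | 3.00 M |  | 20 d |

| run | time / d | left-handed product / % | right-handed product / % | left-handed substrate / % |
|---|---|---|---|---|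
| north-west | 1.25 | 0.2 | 0 | 49.0 |
| north-west | 4.00 | 1.3 | 1.4 | 47.8 |
| north-west | 6.00 | 3.4 | 1.8 | 49.3 |
| north-west | 10.0 | 4.5 | 2.5 | 45.6 |
| north-east | 1.25 | 0.2 | 0 | 50.5 |
| north-east | 4.00 | 1.2 | 1.3 | 49.0 |
| north-east | 6.00 | 2.6 | 0.3 | 48.1 |
| north-east | 10.0 | 4.6 | 2.9 | 46.5 |
| north | 0.833 | 0 | 0.8 | 49.9 |
| north | 1.67 | 0.7 | 0.1 | 49.4 |
| north | 4.00 | 1.8 | 1.5 | 49.1 |
| north | 10.0 | 5.4 | 2.4 | 46.0 |

(each reading ± 0.5 percentage points)

- excess of left-handed product over right-handed product at the end for violet, red, green, in this order
- how the row runs (hardly changes / falls all the way / rises, then falls / falls, then rises / rises all the way)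

- catalyst is single-handed; left-handed substrate and right-handed substrate are mirror images of each other, charged as a racemate, each of them at the stated concentration
- given per volume of solution although it is solid: solid reagent
- what was read earlier has a scatter of 0.5 percentage points, one standard deviation
- at the start none of the solid reagent is in solution
- an excess is the difference of the two amounts in percent of their sum
- "hardly changes" means that all values lie within two and a half points (for a concentration: within two and a half percent of the largest)

- I first asked how far the row would move if each given number were off, and the catalyst and substrate charges needed least care: at 56 mM and 0.56 M they match the runs, so their effect already sits inside the readings.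
- The solid reagent charge looked harmless while the solid lasts, since a charge 3.02 times larger took the summed products at 10.0 d merely from 7.00% to 7.80%, with a scatter of 0.5 percentage points on each reading; but violet's 0.800 M is less than the 0.96 M of the lowest run.
- The product readings had to be known best, because the excess at 10.0 d read 28.6%, 22.7% and 38.5% across the runs; so I pooled them, and means of 4.83% and 2.60% gave me 30.0%.
- Violet's charge lies below the 1.12 M of substrates, which makes solid reagent the limiting reagent by charge, so I took one solid reagent per product and a steady pace of 8.33 mM/d, and reckoned the draw, the solid reagent that the product made by the asked time takes from the charge, as 0.167 M.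
- Violet's charge was 4.80 times the draw, so I expected a flat row.
- The forecast gave 28%, 28% and 28%, a row that hardly changes, holding that “the solid never runs out”; its figure lies below mine, and it holds that faster depletion of the left-handed substrate trims the excess slightly.

- The flasks gave 30.0%, 30.0% and 30.0%, a row that hardly changes.

    coupling partner + catalyst + left-handed substrate → catalyst + left-handed product (k = 0.274 /M²/h)
    coupling partner + catalyst + right-handed substrate → catalyst + right-handed product (k = 0.147 /M²/h)
    left-handed substrate ⇌ right-handed substrate (k = 0.0259 /h)
    solid reagent ⇌ coupling partner, rate k4*(cs4 - [coupling partner]) while solid is left; crystals form when [coupling partner] > cs4 (solubility = 0.0510 M, k = 0.0209 /h)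

- At the end violet and green both held coupling partner at 0.0331 M. The draw is 20.9% of violet's charge, and 78.0% of that charge was left there, solid or dissolved; it is 5.55% of green's charge, and green had 94% of its charge left, solid or dissolved.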